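The numbers in the tables were computed for substances that don't exist, noise included.

**Late readings.** At their last readings, Tuesday's and Saturday's flasks started from different charges of partner, yet each has lost nearly the same fraction of it. That fraction is what I follow.

all flasks: substrate 0.050 M; initiator 2 mol%

| flask | partner | remark | time |
|---|---|---|---|
| Tuesday's | 0.90 equiv | run made earlier |  |
| Saturday's | 1.3 equiv | run made earlier |  |
| green | 1.00 equiv |  | 1.0 h |
| violet | 2.00 equiv |  | 1.0 h |

| run | time / min | substrate / % | target / % |
|---|---|---|---|
| Tuesday's | 3.00 | 92.4 | 5.4 |
| Tuesday's | 6.00 | 85.5 | 10.6 |
| Tuesday's | 12.0 | 74.2 | 17.4 |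
| Tuesday's | 20.0 | 64.3 | 25.6 |
| Tuesday's | 40.0 | 43.3 | 41.2 |
| Saturday's | 3.00 | 88.5 | 6.3 |
| Saturday's | 6.00 | 79.5 | 13.5 |
| Saturday's | 12.0 | 64.1 | 24.9 |
| Saturday's | 20.0 | 50.0 | 36.3 |
| Saturday's | 40.0 | 24.8 | 59.4 |

(each reading ± 1 percentage point)

- percent here means substrate units held: one ended chains counts as two
- what is said of by-product includes idle adduct
- the numbers in the tables scatter with a standard deviation of 1 percentage point
- reactions considered so far: initiator -> 2 initiating radical; substrate + initiating radical -> capped initiator + first chain carrier; partner + first chain carrier -> target + second chain carrier; substrate + second chain carrier -> by-product + first chain carrier; first chain carrier -> ended carrier; 2 first chain carrier -> ended chains; substrate + by-product <-> idle adduct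
- what has gone from substrate into another species counts as reacted, even if it can come back

1. part of the substrate that has reacted at the end, green
2. part of the substrate that has reacted at the end, violet
3. what raising the equivalents of partner from its lowest to its highest value here does to the part of the substrate that has reacted (changes below 5 percentage points count as none) (it falls / no change / it rises)

**Partner clock.** Partner is spent in its step with the first chain carrier, rate constant k. If the carrier's concentration c does not depend on partner, partner is pseudo-first-order, and its rate law integrates in closed form: θ = ln(partner charged / partner left) = ∫kc dt. Target counts the partner spent, so the tables give θ. At 40.0 min, Tuesday's run gives 0.612 and Saturday's 0.611, although their equivalents differ.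

**Running forward.** I take c to follow the initiator, which falls exponentially, so each equal interval adds a constant factor x of the one before. The mean θ is 0.331 at 20.0 min and 0.611 at 40.0 min, so x is 0.846. One more interval gives the partner clock at the asked time, 0.848.

**Green.** Partner left is 42.8% of its charge, so with 1.00 equiv green's target is 57.2%. Substrate in neither table column averages 15.6% at the last readings. I carry that over, because green's target lies between those two readings. My green figure is 72.8%.

**Violet.** With 2.00 equiv, my reckoning puts target equal to the substrate charged at θ = 0.693, which is less than the clock I reckoned for the asked time. I say 100% reacted, a rise of 27 percentage points.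

The forecast gives 72%, 98% and "it rises", with the words “substrate is essentially exhausted by 60 min”.

The flasks give 72.4% and 100%; the trend is it rises, by 28 points.

    initiator → 2 initiating radical (k = 0.0100 min⁻¹)
    substrate + initiating radical → capped initiator + first chain carrier (k = 9.40 × 10⁵ M⁻¹ s⁻¹)
    partner + first chain carrier → target + second chain carrier (k = 44000 M⁻¹ s⁻¹)
    substrate + second chain carrier → by-product + first chain carrier (k = 5.30 × 10⁵ M⁻¹ s⁻¹)
    first chain carrier → ended carrier (k = 2600 min⁻¹)
    2 first chain carrier → ended chains (k = 3.00 × 10⁸ M⁻¹ s⁻¹)
    substrate + by-product ⇌ idle adduct, settled at all times (K = 22.0 M⁻¹)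

**What stands.** Green ends with 43% of its partner, a clock of 0.844. In green at the asked time, the first chain carrier goes to partner 22 times as fast as to ended carrier. Violet's answer moves by 5 points with partner down at 1.55 equiv or initiator at 1.4 mol%.

**Second flask.** With 0.250 equiv of partner and the same clock, I reckon 14.3% target. That neighbour of green gives 14.3%.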